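**Strategy.** The tetrahydrofuran ring is cut at O1–C2 and C2–C3; its C2 aryl group and both ether arms are added afterwards. This works because C2 is a single carbon wedged between O1 and C3, which carries a methyl group. In one operation a hydroxyl-directed rhodium hydroformylation places carbon monoxide on the internal vinyl carbon of a syn homoallylic alcohol, turns the vinyl CH2 into the C3 methyl and lets the new aldehyde close onto the C5 oxygen as a γ-lactol. The precursor is (1S,2R)-1-[4-(benzyloxy)-3-methoxyphenyl]-2-methylbut-3-en-1-ol, one crotylboration from O-benzylvanillin. The lactol then takes the second aryl ring at C2, and the two lactate-derived arms follow.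

Key step: step 2

Remark (assumptions): ring atoms are numbered O1, C2 (the carbon from CO), C3, C4, C5 (the carbinol carbon of the precursor); in each arm C7'' is the carbinol carbon and C8'' the ether carbon. The phosphorus ligand of step 2 is taken as an available catalyst component; it is substoichiometric and leaves no atoms in the product. From bisphenol 14 onward the core has twofold symmetry, so steps 6 to 9 act on both ends at once, and each twofold step takes up two molecules of its partner (equivalents are given on the Conditions lines).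

**Step 1**
Reactants: 1 4-(benzyloxy)-3-methoxybenzaldehyde; 2 cis-2-butene
Product: 5 (1S,2R)-1-[4-(benzyloxy)-3-methoxyphenyl]-2-methylbut-3-en-1-ol (syn), via (Z)-crotylpotassium 3 (not isolated), via (Z)-crotyldiisopinocampheylborane 4 (not isolated)
Conditions: 2, KOt-Bu, n-BuLi, THF, −78 to −45 °C; (−)-Ipc2BOMe [from (+)-α-pinene], −78 °C; BF3·OEt2; 1, −78 °C; NaOH, H2O2, rt
Reagents that add atoms: none
Why: Brown crotylboration: borane 4 adds through a closed chair transition state that turns the Z geometry into the syn relationship, and the isopinocampheyl groups from (+)-α-pinene direct the crotyl unit to the si face of the aldehyde, which sets the carbinol carbon as S and the methyl-bearing carbon as R (future C5 and C4).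

**Step 2**
Reactants: 5 (1S,2R)-1-[4-(benzyloxy)-3-methoxyphenyl]-2-methylbut-3-en-1-ol; 6 carbon monoxide
Product: 8 (3R,4R,5S)-5-[4-(benzyloxy)-3-methoxyphenyl]-3,4-dimethyloxolan-2-ol (anomeric mixture), via open-chain hydroxy aldehyde 7 (not isolated)
Conditions: Rh(acac)(CO)2 (2 mol %), 2-methoxy-1-methyl-3-phenyl-2,3-dihydro-1H-1,3-benzazaphosphole (20 mol %), p-toluenesulfonic acid (0.2 mol %), CO/H2 (1:1, 200 psi), benzene, 45 °C; then 1,8-diazabicyclo[5.4.0]undec-7-ene (DBU, 0.2 equiv), rt
Reagents that add atoms: none
Why: The carbinol hydroxyl of 5 exchanges reversibly with the methoxy group on the N,O-acetal carbon of the ligand, the bound phosphorus holds the rhodium hydride beside the vinyl group, and intramolecular hydride transfer to the terminal CH2 leaves rhodium on the internal carbon; CO insertion and hydrogenolysis of the acyl then release branched aldehyde 7. The closest known reaction type is the branch-selective hydroformylation of homoallylic alcohols under catalytic, reversibly bound directing ligands, which delivers γ-lactols. The oxolane ring closes by 5-exo-trig addition of the C5 hydroxyl to the aldehyde carbon, so O1–C2 forms right after C2–C3. The new stereocentre C3 is biased in the cyclic rhodium alkyl by the neighbouring C4 methyl and, because it lies α to the masked aldehyde, is then funnelled by DBU through open form 7 to the 3,4-trans lactol, in which the C3 methyl lies on the face opposite the C4 methyl and the C5 aryl group; C2 stays an anomer mixture because step 4 flattens it. The step needs branched over linear regioselectivity, and the substrate secures it through its homoallylic hydroxyl, which tethers the catalyst two atoms from the alkene and later serves as the ring oxygen. The benzyl and methyl aryl ethers are inert to CO/H2 and rhodium, and the acid co-catalyst is kept at trace level to spare the electron-rich benzylic alcohol.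

**Step 3**
Reactants: 8 (3R,4R,5S)-5-[4-(benzyloxy)-3-methoxyphenyl]-3,4-dimethyloxolan-2-ol
Product: 9 (3R,4R,5S)-5-[4-(benzyloxy)-3-methoxyphenyl]-3,4-dimethyl-2-(phenylsulfonyl)oxolane (anomeric mixture)
Conditions: PhSO2H, CaCl2, CH2Cl2, 0 °C to rt
Reagents that add atoms: benzenesulfinic acid, O=S(O)c1ccccc1
Why: Acid-mediated anomeric exchange (lactol to 2-sulfonyl ether): the lactol ionises to the oxocarbenium ion, the sulfinate captures it at sulfur and CaCl2 takes up the water, while C3, C4 and C5 are untouched and the configuration at C2 does not matter.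

**Step 4**
Reactants: 9 the 2-sulfonyl oxolane; 10 1-(benzyloxy)-4-bromo-2-methoxybenzene
Product: 13 (2S,3R,4R,5S)-2,5-bis[4-(benzyloxy)-3-methoxyphenyl]-3,4-dimethyloxolane, via arylmagnesium bromide 11 (not isolated), via arylzinc bromide 12 (not isolated)
Conditions: 10, Mg, THF, rt; ZnBr2, THF, rt; then 9, THF, rt
Reagents that add atoms: none
Why: Substitution of a 2-sulfonyl cyclic ether by an organozinc halide (Grignard formation, transmetalation, zinc-assisted ionisation, aryl transfer): the oxocarbenium ion prefers the envelope with C4 out of plane and both methyl groups pseudoequatorial, and aryl transfer to the inside face of that envelope places the new aryl group on C2 cis to the C3 methyl and trans to the C5 aryl group (2S).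

**Step 5**
Reactants: 13 the bis(benzyl ether)
Product: 14 4,4'-[(2S,3R,4R,5S)-3,4-dimethyloxolane-2,5-diyl]bis(2-methoxyphenol)
Conditions: H2 (1 atm), 10% Pd/C, EtOAc, rt
Reagents that add atoms: none
Why: Catalytic hydrogenolysis of benzyl aryl ethers, which in neutral ethyl acetate should be much faster than cleavage of the benzylic C–O bonds of the ring, so the reaction is stopped after two equivalents of hydrogen; no stereocentre is involved.

**Step 6**
Reactants: 14 the bisphenol; 15 ethyl (S)-lactate (3 equiv)
Product: 16 diethyl (2R,2'R)-2,2'-{[(2S,3R,4R,5S)-3,4-dimethyloxolane-2,5-diyl]bis[(2-methoxy-4,1-phenylene)oxy]}dipropanoate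
Conditions: 15 (3 equiv), PPh3 (3 equiv), i-PrO2CN=NCO2i-Pr (DIAD, 3 equiv), THF, 0 °C to rt
Reagents that add atoms: none
Why: Twofold Mitsunobu etherification: each of the two phenols displaces the phosphonium-activated hydroxyl of one lactate molecule in an SN2 step with inversion, so the S centre of 15 becomes the R centre C8'' of each arm, and the two phenols are equivalent by the twofold symmetry of 14.

**Step 7**
Reactants: 16 the bis(ethyl ester)
Product: 17 (2R,2'R)-2,2'-{[(2S,3R,4R,5S)-3,4-dimethyloxolane-2,5-diyl]bis[(2-methoxy-4,1-phenylene)oxy]}bis(N-methoxy-N-methylpropanamide)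
Conditions: MeNH(OMe)·HCl (4 equiv), i-PrMgCl (8 equiv), THF, −20 to 0 °C
Reagents that add atoms: N,O-dimethylhydroxylamine hydrochloride, CNOC.Cl
Why: Ester aminolysis to the Weinreb amide at both ester groups by the chloromagnesium amide made in the flask, a reagent that is nucleophilic and only weakly basic at this temperature, so the C8'' centres beside the carbonyl groups should keep their configuration.

**Step 8**
Reactants: 17 the bis(Weinreb amide); 18 3,4-dimethoxyphenylmagnesium bromide (3 equiv)
Product: 19 (2R,2'R)-2,2'-{[(2S,3R,4R,5S)-3,4-dimethyloxolane-2,5-diyl]bis[(2-methoxy-4,1-phenylene)oxy]}bis[1-(3,4-dimethoxyphenyl)propan-1-one]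
Conditions: 18 (3 equiv), THF, 0 °C; aq NH4Cl
Reagents that add atoms: none
Why: Twofold Weinreb ketone synthesis: one molecule of the aryl Grignard reagent adds to each of the two amide groups, so two aryl groups from 18 end up in 19, and each magnesium-chelated tetrahedral adduct survives until the quench, which prevents over-addition and keeps the enolisable α-aryloxy ketone from forming under basic conditions.

**Step 9**
Reactants: 19 the bis(ketone)
Product: 20 manassantin A, (1R,1'R,2R,2'R)-2,2'-{[(2S,3R,4R,5S)-3,4-dimethyloxolane-2,5-diyl]bis[(2-methoxy-4,1-phenylene)oxy]}bis[1-(3,4-dimethoxyphenyl)propan-1-ol]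
Conditions: polymer-supported borohydride (polystyrene–CH2NMe3+ BH4−), MeOH, 0 °C to rt
Reagents that add atoms: none
Why: Felkin–Anh-controlled hydride reduction: the ammonium counter-ion cannot chelate, so each ketone should react with its aryloxy group anti to the incoming hydride, which passes the hydrogen and not the methyl on C8'' and gives the threo (7''R,8''R) carbinol in both arms.

**Compound list**
1 | 4-(benzyloxy)-3-methoxybenzaldehyde (O-benzylvanillin) | COc1cc(C=O)ccc1OCc1ccccc1 | starting material
2 | cis-2-butene | C/C=C\C | starting material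
3 | (Z)-crotylpotassium | C/C=C\C[K] | intermediate
4 | (Z)-crotyldiisopinocampheylborane, isopinocampheyl groups from (+)-α-pinene | C/C=C\CB([C@@H]1C[C@@H]2C[C@H]([C@H]1C)C2(C)C)[C@@H]1C[C@@H]2C[C@H]([C@H]1C)C2(C)C | intermediate
5 | (1S,2R)-1-[4-(benzyloxy)-3-methoxyphenyl]-2-methylbut-3-en-1-ol (syn) | O[C@H](c1ccc(OCc2ccccc2)c(OC)c1)[C@H](C)C=C | intermediate
6 | carbon monoxide | [C-]#[O+] | starting material
7 | (2R,3R,4S)-4-[4-(benzyloxy)-3-methoxyphenyl]-4-hydroxy-2,3-dimethylbutanal | O[C@H](c1ccc(OCc2ccccc2)c(OC)c1)[C@H](C)[C@H](C=O)C | intermediate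
8 | (3R,4R,5S)-5-[4-(benzyloxy)-3-methoxyphenyl]-3,4-dimethyloxolan-2-ol (anomeric mixture) | OC1O[C@H](c2ccc(OCc3ccccc3)c(OC)c2)[C@H](C)[C@H]1C | intermediate
9 | (3R,4R,5S)-5-[4-(benzyloxy)-3-methoxyphenyl]-3,4-dimethyl-2-(phenylsulfonyl)oxolane (anomeric mixture) | O=S(=O)(c1ccccc1)C1O[C@H](c2ccc(OCc3ccccc3)c(OC)c2)[C@H](C)[C@H]1C | intermediate
10 | 1-(benzyloxy)-4-bromo-2-methoxybenzene | COc1cc(Br)ccc1OCc1ccccc1 | starting material
11 | [4-(benzyloxy)-3-methoxyphenyl]magnesium bromide | COc1cc([Mg]Br)ccc1OCc1ccccc1 | intermediate
12 | [4-(benzyloxy)-3-methoxyphenyl]zinc bromide | COc1cc([Zn]Br)ccc1OCc1ccccc1 | intermediate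
13 | (2S,3R,4R,5S)-2,5-bis[4-(benzyloxy)-3-methoxyphenyl]-3,4-dimethyloxolane (2,3-cis, 3,4-trans, 4,5-cis) | COc1cc([C@H]2O[C@H](c3ccc(OCc4ccccc4)c(OC)c3)[C@H](C)[C@H]2C)ccc1OCc1ccccc1 | intermediate
14 | 4,4'-[(2S,3R,4R,5S)-3,4-dimethyloxolane-2,5-diyl]bis(2-methoxyphenol) | COc1cc([C@H]2O[C@H](c3ccc(O)c(OC)c3)[C@H](C)[C@H]2C)ccc1O | intermediate
15 | ethyl (S)-lactate | CCOC(=O)[C@H](C)O | starting material
16 | diethyl (2R,2'R)-2,2'-{[(2S,3R,4R,5S)-3,4-dimethyloxolane-2,5-diyl]bis[(2-methoxy-4,1-phenylene)oxy]}dipropanoate | CCOC(=O)[C@@H](C)Oc1ccc([C@H]2O[C@H](c3ccc(O[C@H](C)C(=O)OCC)c(OC)c3)[C@H](C)[C@H]2C)cc1OC | intermediate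
17 | (2R,2'R)-2,2'-{[(2S,3R,4R,5S)-3,4-dimethyloxolane-2,5-diyl]bis[(2-methoxy-4,1-phenylene)oxy]}bis(N-methoxy-N-methylpropanamide) | CON(C)C(=O)[C@@H](C)Oc1ccc([C@H]2O[C@H](c3ccc(O[C@H](C)C(=O)N(C)OC)c(OC)c3)[C@H](C)[C@H]2C)cc1OC | intermediate
18 | 3,4-dimethoxyphenylmagnesium bromide (commercial 0.5 M solution in THF) | COc1ccc([Mg]Br)cc1OC | starting material
19 | (2R,2'R)-2,2'-{[(2S,3R,4R,5S)-3,4-dimethyloxolane-2,5-diyl]bis[(2-methoxy-4,1-phenylene)oxy]}bis[1-(3,4-dimethoxyphenyl)propan-1-one] | COc1ccc(C(=O)[C@@H](C)Oc2ccc([C@H]3O[C@H](c4ccc(O[C@H](C)C(=O)c5ccc(OC)c(OC)c5)c(OC)c4)[C@H](C)[C@H]3C)cc2OC)cc1OC | intermediate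
20 | manassantin A | COc1ccc([C@@H](O)[C@@H](C)Oc2ccc([C@H]3O[C@H](c4ccc(O[C@H](C)[C@H](O)c5ccc(OC)c(OC)c5)c(OC)c4)[C@H](C)[C@H]3C)cc2OC)cc1OC | target

**Count.** Total: 9 steps. Longest linear sequence: 9 steps (1 to 20).

**Steps most likely to fail**

Step 2 (key step). What may go wrong: rhodium hydride adds without the tether and ends on the terminal carbon (linear aldehyde, six-membered lactol); the alkene migrates; or the electron-rich benzylic alcohol ionises under the acid co-catalyst. The fallback sets out from 5 and comes back at 8. It no longer brings the one-carbon unit in as CO: the vinyl terminus is oxidised to become C2 and the C3 methyl is added by enolate alkylation. Hydroboration of 5 with 9-borabicyclo[3.3.1]nonane in THF and work-up with NaOH/H2O2 should give (1S,2R)-1-[4-(benzyloxy)-3-methoxyphenyl]-2-methylbutane-1,4-diol F1. Catalytic 2,2,6,6-tetramethylpiperidin-1-oxyl with PhI(OAc)2 in CH2Cl2 should oxidise the primary alcohol selectively and carry the resulting lactol on to (4R,5S)-5-[4-(benzyloxy)-3-methoxyphenyl]-4-methyloxolan-2-one F2. Deprotonation with LiN(SiMe3)2 in THF at −78 °C and methylation with MeI should bring the methyl in anti to the C4 methyl and give (3R,4R,5S)-5-[4-(benzyloxy)-3-methoxyphenyl]-3,4-dimethyloxolan-2-one F3. Reduction with i-Bu2AlH in CH2Cl2 at −78 °C should give lactol 8.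

Step 9. What may go wrong: poor facial selectivity at one or both ketones, which would give erythro arms; the bias from C8'' alone is modest and has to operate twice. The fallback sets out from 19 and ends at 20. It moves stereocontrol from the substrate to a chiral catalyst: Corey–Bakshi–Shibata reduction with (R)-1-methyl-3,3-diphenyltetrahydro-1H,3H-pyrrolo[1,2-c][1,3,2]oxazaborole and BH3·SMe2 in THF at −20 °C. The catalyst treats the aryl group as the large substituent and delivers hydride to the face that gives the (R) carbinol here, the same sense as the Felkin–Anh preference, so the two effects should reinforce. No compound outside the list is formed (F0).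

Step 6. What may go wrong: incomplete twofold etherification, because each phenol sits beside a methoxy group and the activated lactate can be lost by elimination to ethyl acrylate, so the mono-ether accumulates. The fallback sets out from 14 and comes back at 19, replacing steps 6 to 8. Each arm is made first as an α-sulfonyloxy ketone and joined by direct SN2 O-alkylation. Ethyl (S)-lactate 15 and neat pyrrolidine should give (S)-2-hydroxy-1-(pyrrolidin-1-yl)propan-1-one F4. Excess 18 in THF should convert it, through its magnesium alkoxide, into (S)-1-(3,4-dimethoxyphenyl)-2-hydroxypropan-1-one F5. TsCl in pyridine should give (S)-1-(3,4-dimethoxyphenyl)-1-oxopropan-2-yl 4-methylbenzenesulfonate F6. Bisphenol 14, this tosylate (2.5 equiv) and the phosphazene base 2-tert-butylimino-2-diethylamino-1,3-dimethylperhydro-1,3,2-diazaphosphorine (BEMP) in CH2Cl2 at rt should give 19 by twofold SN2 with inversion (S to R at C8''), one tosylate molecule reacting at each phenol.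

Step 4 is ranked below these three: substitution of a 2-sulfonyl cyclic ether by an arylzinc halide is an established reaction, and its facial outcome follows from the preferred envelope of the ring.

**Further compounds**
F1 | step 2 | (1S,2R)-1-[4-(benzyloxy)-3-methoxyphenyl]-2-methylbutane-1,4-diol | O[C@H](c1ccc(OCc2ccccc2)c(OC)c1)[C@H](C)CCO
F2 | step 2 | (4R,5S)-5-[4-(benzyloxy)-3-methoxyphenyl]-4-methyloxolan-2-one | O=C1O[C@H](c2ccc(OCc3ccccc3)c(OC)c2)[C@H](C)C1
F3 | step 2 | (3R,4R,5S)-5-[4-(benzyloxy)-3-methoxyphenyl]-3,4-dimethyloxolan-2-one | O=C1O[C@H](c2ccc(OCc3ccccc3)c(OC)c2)[C@H](C)[C@H]1C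
F4 | step 6 | (S)-2-hydroxy-1-(pyrrolidin-1-yl)propan-1-one | C[C@H](O)C(=O)N1CCCC1
F5 | step 6 | (S)-1-(3,4-dimethoxyphenyl)-2-hydroxypropan-1-one | C[C@H](O)C(=O)c1ccc(OC)c(OC)c1
F6 | step 6 | (S)-1-(3,4-dimethoxyphenyl)-1-oxopropan-2-yl 4-methylbenzenesulfonate | C[C@H](OS(=O)(=O)c1ccc(C)cc1)C(=O)c1ccc(OC)c(OC)c1
F0 | step 9 | none | none
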